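**Plan**

- Retrosynthesis: the two O–Si bonds and the C4 oxidation level are adjusted last. The two aryl–prenyl bonds (at C6 and C3') are cut back to aryl bromides. The pyranone ring is then cut at O1–C2 and C4–C4a to 4-bromoresorcinol and a 3-hydroxy-2-arylpropanoic acid, and that acid at C2–C3 to an arylacetic acid and formaldehyde.
- Forward: C2 is attached to the B-ring acid; one annulation fuses the C2–C3–C4 unit onto the A ring and closes the pyranone ring; both prenyl groups follow by twofold Stille coupling, so they never meet the Lewis acid.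
- Enabling feature: C4a of the resorcinol A ring lies ortho to O1 and para to the 7-OH, so O1/C4a act as a 1,3-dinucleophile toward the acyl carbon C4 and the β-carbon C2 of the α-aryl three-carbon unit. Bromine at C6 and C3' holds the prenyl positions, and at C6 it also blocks that ring carbon.
- Stereochemistry: C3 (benzylic, α to C4=O) is labile and is left racemic through the acidic, hot and Pd steps. It is set late by Ru/TsDPEN transfer hydrogenation with dynamic kinetic resolution ((3S,4S)-cis-alcohol); buffered re-oxidation of C4 and non-basic desilylation should keep (3S).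

Key step: step 2

Remark: the (S,S)-Ru/TsDPEN catalyst is assigned by analogy with the (S)-selective reduction of 4-chromanone and 1-tetralone; BF3·OEt2 in step 2 is counted as promoter and medium.

**Step 1**
Reactants: 1 2-(3-bromo-4-hydroxyphenyl)acetic acid; 2 formaldehyde (used as paraformaldehyde)
Product: 4 rac-2-(3-bromo-4-hydroxyphenyl)-3-hydroxypropanoic acid, via Ivanov reagent 3 (not isolated)
Conditions: i-PrMgCl (3.3 equiv), THF, 0 → 40 °C; (CH2O)n, 0 °C → rt; aq. HCl
Reagents that add atoms: formaldehyde (2), C=O
Why: Ivanov reaction: the chloromagnesium enediolate of the arylacetic acid (a third equivalent of base masks the phenol, and the aryl bromide is inert to i-PrMgCl without LiCl) adds to formaldehyde in an aldol-type hydroxymethylation; the new stereocenter is racemic and is erased in step 2.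

**Step 2**
Reactants: 4 rac-2-(3-bromo-4-hydroxyphenyl)-3-hydroxypropanoic acid; 5 4-bromoresorcinol (4-bromobenzene-1,3-diol)
Product: 8 rac-6-bromo-3-(3-bromo-4-hydroxyphenyl)-7-hydroxychroman-4-one, via hydroxy ketone 6 (not isolated), via aryl vinyl ketone 7 (not isolated)
Conditions: BF3·OEt2 (neat), 80 °C; then aq. NaOAc, EtOH, 60 °C
Reagents that add atoms: 4-bromoresorcinol (5), Oc1ccc(Br)c(O)c1
Why: BF3 activates the carboxyl group of 4 (mixed anhydride/acylium equivalent), which acylates 5 at C6 in a Friedel–Crafts reaction to give the BF2-chelated hydroxy ketone 6; the acidic α-aryl position enolizes and the β-hydroxyl leaves (E1cB-type dehydration) to give the aryl vinyl ketone 7, and a dehydration-first path through the 2-arylacrylic acid converges on the same enone. Once the chelate is hydrolysed (aq. NaOAc) the ortho phenol oxygen adds to the CH2 terminus, so the C4–C4a and O1–C2 bonds arise in one operation. The closest known reaction type is the BF3- or Brønsted-acid-mediated synthesis of 7-hydroxychroman-4-ones from resorcinols and acrylic or 3-hydroxy acids (tandem Friedel–Crafts acylation/oxa-Michael addition). The pyranone ring closes by 6-endo-trig oxa-Michael addition. C3 is created by unselective ketonization of the enol and is intentionally racemic here; it is set in step 5. The step needs regioselective C-acylation: C6 of 5 is ortho to one OH and para to the other, bromine occupies the other activated carbon, the ring carbon between the two hydroxyls is hindered, only the hydroxyl ortho to the new acyl group can reach the CH2 carbon, and the primary, non-cation-stabilized CH2 disfavours the competing C-alkylation to a dihydrocoumarin.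

**Step 3**
Reactants: 8 rac-6-bromo-3-(3-bromo-4-hydroxyphenyl)-7-hydroxychroman-4-one; 9 tert-butyldimethylsilyl chloride
Product: 10 rac-6-bromo-3-[3-bromo-4-(tert-butyldimethylsilyloxy)phenyl]-7-(tert-butyldimethylsilyloxy)chroman-4-one
Conditions: TBSCl (2.5 equiv), imidazole (5 equiv), DMF, rt
Reagents that add atoms: tert-butyldimethylsilyl chloride (9), CC(C)(C)[Si](C)(C)Cl
Why: Standard imidazole-mediated silylation of both phenols gives aryl silyl ethers that should tolerate Pd(0), formic acid/triethylamine and the periodinane and can be removed at the end without base.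

**Step 4**
Reactants: 10 rac-6-bromo-3-[3-bromo-4-(tert-butyldimethylsilyloxy)phenyl]-7-(tert-butyldimethylsilyloxy)chroman-4-one; 11 tributyl(3-methylbut-2-en-1-yl)stannane
Product: 12 rac-7-(tert-butyldimethylsilyloxy)-3-[4-(tert-butyldimethylsilyloxy)-3-(3-methylbut-2-en-1-yl)phenyl]-6-(3-methylbut-2-en-1-yl)chroman-4-one
Conditions: 11 (3 equiv), Pd(PPh3)4 (10 mol %), DMF (degassed), 95 °C
Reagents that add atoms: tributyl(3-methylbut-2-en-1-yl)stannane (11), CCCC[Sn](CCCC)(CCCC)CC=C(C)C
Why: Twofold Stille coupling: oxidative addition of Pd(0) into each aryl bromide, transmetalation with the prenylstannane and reductive elimination at the less hindered allyl terminus should give the linear prenyl arenes, and the neutral conditions leave the silyl ethers and the still racemic ketone untouched.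

**Step 5**
Reactants: 12 rac-7-(tert-butyldimethylsilyloxy)-3-[4-(tert-butyldimethylsilyloxy)-3-(3-methylbut-2-en-1-yl)phenyl]-6-(3-methylbut-2-en-1-yl)chroman-4-one
Product: 13 (3S,4S)-7-(tert-butyldimethylsilyloxy)-3-[4-(tert-butyldimethylsilyloxy)-3-(3-methylbut-2-en-1-yl)phenyl]-6-(3-methylbut-2-en-1-yl)chroman-4-ol (cis)
Conditions: RuCl[(S,S)-TsDPEN](p-cymene) (2 mol %), HCO2H/Et3N (5:2), EtOAc, 40 °C
Reagents that add atoms: none
Why: Asymmetric transfer hydrogenation with dynamic kinetic resolution: triethylamine equilibrates the C3 epimers through the enol while the (S,S)-Ru/TsDPEN hydride should reduce only the (3S)-ketone, from the C4 face anti to the 3-aryl group, so that C3 (S) and C4 (S, cis) are both set by the catalyst; the prenyl olefins are not reduced under transfer hydrogenation.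

**Step 6**
Reactants: 13 (3S,4S)-7-(tert-butyldimethylsilyloxy)-3-[4-(tert-butyldimethylsilyloxy)-3-(3-methylbut-2-en-1-yl)phenyl]-6-(3-methylbut-2-en-1-yl)chroman-4-ol
Product: 14 (3S)-7-(tert-butyldimethylsilyloxy)-3-[4-(tert-butyldimethylsilyloxy)-3-(3-methylbut-2-en-1-yl)phenyl]-6-(3-methylbut-2-en-1-yl)chroman-4-one
Conditions: Dess–Martin periodinane (1.3 equiv), pyridine (buffer), CH2Cl2, 0 °C
Reagents that add atoms: none
Why: Dess–Martin oxidation of the benzylic carbinol under pyridine-buffered, non-basic conditions at 0 °C should return the C4 ketone without enolization of the adjacent C3 stereocenter, and neither the prenyl olefins nor the silyl ethers should react.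

**Step 7**
Reactants: 14 (3S)-7-(tert-butyldimethylsilyloxy)-3-[4-(tert-butyldimethylsilyloxy)-3-(3-methylbut-2-en-1-yl)phenyl]-6-(3-methylbut-2-en-1-yl)chroman-4-one
Product: 15 (3S)-7-hydroxy-3-[4-hydroxy-3-(3-methylbut-2-en-1-yl)phenyl]-6-(3-methylbut-2-en-1-yl)chroman-4-one
Conditions: HF·pyridine, pyridine, THF, 0 °C → rt
Reagents that add atoms: none
Why: Fluoride-mediated cleavage of both aryl silyl ethers under weakly acidic, pyridine-buffered conditions avoids the base that would epimerize C3 and the strong acid that would cyclize the ortho-prenylphenols.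

**Compound list**

1 | 2-(3-bromo-4-hydroxyphenyl)acetic acid | OC(=O)Cc1ccc(O)c(Br)c1 | starting material
2 | formaldehyde (used as paraformaldehyde) | C=O | starting material
3 | Ivanov reagent of 1 (tris-chloromagnesium enediolate/phenoxide; not isolated) | [O-]C([O-])=Cc1ccc([O-])c(Br)c1.Cl[Mg+].Cl[Mg+].Cl[Mg+] | intermediate
4 | rac-2-(3-bromo-4-hydroxyphenyl)-3-hydroxypropanoic acid | OCC(C(=O)O)c1ccc(O)c(Br)c1 | intermediate
5 | 4-bromoresorcinol (4-bromobenzene-1,3-diol) | Oc1ccc(Br)c(O)c1 | starting material
6 | rac-1-(5-bromo-2,4-dihydroxyphenyl)-2-(3-bromo-4-hydroxyphenyl)-3-hydroxypropan-1-one (not isolated) | OCC(C(=O)c1cc(Br)c(O)cc1O)c1ccc(O)c(Br)c1 | intermediate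
7 | 1-(5-bromo-2,4-dihydroxyphenyl)-2-(3-bromo-4-hydroxyphenyl)prop-2-en-1-one (not isolated) | C=C(C(=O)c1cc(Br)c(O)cc1O)c1ccc(O)c(Br)c1 | intermediate
8 | rac-6-bromo-3-(3-bromo-4-hydroxyphenyl)-7-hydroxychroman-4-one | O=C1c2cc(Br)c(O)cc2OCC1c1ccc(O)c(Br)c1 | intermediate
9 | tert-butyldimethylsilyl chloride | CC(C)(C)[Si](C)(C)Cl | starting material
10 | rac-6-bromo-3-[3-bromo-4-(tert-butyldimethylsilyloxy)phenyl]-7-(tert-butyldimethylsilyloxy)chroman-4-one | CC(C)(C)[Si](C)(C)Oc1ccc(C2COc3cc(O[Si](C)(C)C(C)(C)C)c(Br)cc3C2=O)cc1Br | intermediate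
11 | tributyl(3-methylbut-2-en-1-yl)stannane | CCCC[Sn](CCCC)(CCCC)CC=C(C)C | starting material
12 | rac-7-(tert-butyldimethylsilyloxy)-3-[4-(tert-butyldimethylsilyloxy)-3-(3-methylbut-2-en-1-yl)phenyl]-6-(3-methylbut-2-en-1-yl)chroman-4-one | CC(C)=CCc1cc(C2COc3cc(O[Si](C)(C)C(C)(C)C)c(CC=C(C)C)cc3C2=O)ccc1O[Si](C)(C)C(C)(C)C | intermediate
13 | (3S,4S)-7-(tert-butyldimethylsilyloxy)-3-[4-(tert-butyldimethylsilyloxy)-3-(3-methylbut-2-en-1-yl)phenyl]-6-(3-methylbut-2-en-1-yl)chroman-4-ol (cis) | CC(C)=CCc1cc([C@H]2COc3cc(O[Si](C)(C)C(C)(C)C)c(CC=C(C)C)cc3[C@H]2O)ccc1O[Si](C)(C)C(C)(C)C | intermediate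
14 | (3S)-7-(tert-butyldimethylsilyloxy)-3-[4-(tert-butyldimethylsilyloxy)-3-(3-methylbut-2-en-1-yl)phenyl]-6-(3-methylbut-2-en-1-yl)chroman-4-one | CC(C)=CCc1cc([C@H]2COc3cc(O[Si](C)(C)C(C)(C)C)c(CC=C(C)C)cc3C2=O)ccc1O[Si](C)(C)C(C)(C)C | intermediate
15 | (3S)-7-hydroxy-3-[4-hydroxy-3-(3-methylbut-2-en-1-yl)phenyl]-6-(3-methylbut-2-en-1-yl)chroman-4-one | CC(C)=CCc1cc([C@H]2COc3cc(O)c(CC=C(C)C)cc3C2=O)ccc1O | target

**Step count and risks**

Total step count: 7. Longest linear sequence: 7 steps (from 1 to 15).

Steps most likely to fail: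

1. Step 2 (annulation). The hydroxy acid may oligomerize by self-esterification, the arene may be alkylated at carbon instead of acylated (dihydrocoumarin pathway), or dehydration and ring closure may stay incomplete. Fallback: the same ring is built in the deoxybenzoin order of bond formation. From 1 and 5, BF3·OEt2-mediated Friedel–Crafts acylation should give the deoxybenzoin 1-(5-bromo-2,4-dihydroxyphenyl)-2-(3-bromo-4-hydroxyphenyl)ethan-1-one F1. Mannich-type α-methylenation with paraformaldehyde (2) and catalytic diethylamine in refluxing ethanol, followed by spontaneous oxa-Michael closure, should then give 8, where the route is rejoined.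

2. Step 4 (twofold prenyl transfer). Oxidative addition into the electron-rich ortho-silyloxy aryl bromides may be slow, the prenyl group may be delivered through its γ-carbon (1,1-dimethylallyl isomers), or protodebromination may compete. Fallback: from 10, twofold Stille coupling with allyltributylstannane should give the bis-allyl compound rac-3-[3-allyl-4-(tert-butyldimethylsilyloxy)phenyl]-6-allyl-7-(tert-butyldimethylsilyloxy)chroman-4-one F2, for which no α/γ question exists. Olefin cross-metathesis with excess 2-methyl-2-butene (second-generation Ru benzylidene catalyst, CH2Cl2, 40 °C) then converts both allyl groups into prenyl groups and returns to 12.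

3. Step 6 (re-oxidation). The C3 configuration may erode by enolization of the newly formed ketone during oxidation or work-up. Fallback: the reduction/oxidation detour is avoided. From 12, TMSOTf/Et3N should give the silyl enol ether 7-(tert-butyldimethylsilyloxy)-3-[4-(tert-butyldimethylsilyloxy)-3-(3-methylbut-2-en-1-yl)phenyl]-6-(3-methylbut-2-en-1-yl)-4-(trimethylsilyloxy)-2H-chromene F3. Catalytic enantioselective protonation (chiral BINOL-derived N-triflyl thiophosphoramide, phenol as stoichiometric proton source, toluene, catalyst antipode chosen for 3S) should then give 14 directly, bypassing 13.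

**Further compounds**

F1 | step 2 | 1-(5-bromo-2,4-dihydroxyphenyl)-2-(3-bromo-4-hydroxyphenyl)ethan-1-one | O=C(Cc1ccc(O)c(Br)c1)c1cc(Br)c(O)cc1O
F2 | step 4 | rac-3-[3-allyl-4-(tert-butyldimethylsilyloxy)phenyl]-6-allyl-7-(tert-butyldimethylsilyloxy)chroman-4-one | C=CCc1cc(C2COc3cc(O[Si](C)(C)C(C)(C)C)c(CC=C)cc3C2=O)ccc1O[Si](C)(C)C(C)(C)C
F3 | step 6 | 7-(tert-butyldimethylsilyloxy)-3-[4-(tert-butyldimethylsilyloxy)-3-(3-methylbut-2-en-1-yl)phenyl]-6-(3-methylbut-2-en-1-yl)-4-(trimethylsilyloxy)-2H-chromene | CC(C)=CCc1cc(C2=C(O[Si](C)(C)C)c3cc(CC=C(C)C)c(O[Si](C)(C)C(C)(C)C)cc3OC2)ccc1O[Si](C)(C)C(C)(C)C
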